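Retrosynthetic cuts: first the C-3–prenyl bond of ring A; then the bond from spiro C-5 to the CH2 next to the ring B carbinol, which opens ring B and rearomatises ring A; then the second C-5–CH2 bond; then the aryl–acyl bond.
Enabling feature: spiro C-5 is a phloroglucinol carbon flanked by C-4=O and C-6=O (former phenol carbons). The string C-5–CH2–C(CH3)(OH) in ring B is what an arene carbon leaves when it opens a 2-methyloxirane at its CH2 end.
Forward order: ring C travels inside a temporary cis-bicyclo[3.3.0]octene made from cycloocta-1,5-diene, and ozone cuts its second ring. Ring A arrives as the flat arene from 2-methylphloroglucinol. Ring B closes last, with dearomatisation.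
Stereochemistry, part 1: both ring-fusion CH come from a lipase resolution. Both C(CH3)(OH) centres are set at once by convex-face methyl addition to the C2-symmetric dione skeleton, a symmetry hidden in the C10 unit. The sec-butyl centre comes from (R)-2-methylbutanoic acid.
Stereochemistry, part 2: spiro C-5 comes from a chair transition state steered by a removable OTIPS group on O-4. C-3 comes from a chiral palladium catalyst, because ring B is too remote to bias it.

Key step: step 13

Remark on the chemistry: ring A locants are C-1 (acyl), C-2 (O), C-3 (CH3), C-4 (O), C-5 (spiro carbon), C-6 (O). Enolised ring A compounds are drawn as one tautomer. Racemates 2 and 3 are written as both enantiomers joined by a dot. (R)-2-Methylbutanoic acid is assumed to be bought as the single enantiomer.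

Step 1
Reactants: 1 (1Z,5Z)-cycloocta-1,5-diene
Product: 2 rac-endo,endo-cis-bicyclo[3.3.0]octane-2,6-diyl diacetate
Conditions: Pd(OAc)2 (2 mol %), Pb(OAc)4 (1.1 equiv), AcOH, 25 °C
Reagents that add atoms: lead tetraacetate, CC(=O)O[Pb](OC(C)=O)(OC(C)=O)OC(C)=O
Why: Palladium-catalysed oxidative transannular cyclisation, in which trans-acetoxypalladation, syn insertion of the second alkene and displacement of the oxidised C–Pd bond with inversion should place both acetates endo on the cis-fused bicycle.

Step 2
Reactants: 2 rac-endo,endo-diacetate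
Product: 3 rac-endo,endo-cis-bicyclo[3.3.0]octane-2,6-diol
Conditions: K2CO3 (cat.), MeOH, 25 °C
Reagents that add atoms: none
Why: Zemplén-type transesterification that touches no stereocentre.

Step 3
Reactants: 3 rac-endo,endo-diol
Product: 4 (1R,2S,5R,6S)-cis-bicyclo[3.3.0]octane-2,6-diol
Conditions: immobilised Candida antarctica lipase B, vinyl acetate, MTBE, 30 °C, run to just past half conversion; chromatography
Reagents that add atoms: none
Why: Lipase kinetic resolution in which, by the Kazlauskas rule, the enantiomer with R carbinol carbons should be acylated twice and the wanted (2S,6S)-diol left behind, which fixes both ring-fusion centres.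

Step 4
Reactants: 4 (1R,2S,5R,6S)-diol
Product: 5 (1R,5R)-cis-bicyclo[3.3.0]octane-2,6-dione
Conditions: n-Pr4N[RuO4] (5 mol %), NMO (3 equiv), 4 Å MS, CH2Cl2, 25 °C
Reagents that add atoms: none
Why: Ley–Griffith oxidation; the α-CH centres cannot invert one at a time because a trans-fused bicyclo[3.3.0]octane is too strained.

Step 5
Reactants: 5 (1R,5R)-dione
Product: 7 (1R,5R)-cis-bicyclo[3.3.0]oct-3-ene-2,6-dione, via trimethylsilyl enol ether 6 (not isolated)
Conditions: LDA (1.0 equiv), TMSCl, THF, −78 °C; crude 6, Pd(OAc)2 (1.0 equiv), MeCN, 25 °C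
Reagents that add atoms: none
Why: Kinetic enolisation at the α-CH2 followed by Saegusa–Ito oxidation; the C2 axis makes the two carbonyl groups equivalent, so only one enone can form.

Step 6
Reactants: 7 (1R,5R)-enedione
Product: 8 (1R,2S,5R,6S)-2,6-dimethyl-cis-bicyclo[3.3.0]oct-3-ene-2,6-diol (both CH3 exo, both OH endo)
Conditions: MeLi (3 equiv), CeCl3 (3 equiv, dried), THF, −78 °C; aq NH4Cl
Reagents that add atoms: methyllithium, [Li]C
Why: Organocerium 1,2-addition to ketone and enone alike; the weakly basic reagent should spare the acidic ring-fusion CH, and attack on the convex face sets both tertiary carbinols with CH3 cis to the ring-fusion hydrogens.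

Step 7
Reactants: 8 ene-diol
Product: 10 (1S,2S,3R)-3-[(2R)-1,2-dihydroxypropan-2-yl]-2-(hydroxymethyl)-1-methylcyclopentan-1-ol, via secondary ozonide 9 (not isolated)
Conditions: O3, CH2Cl2, −78 °C; then NaBH4, MeOH, −78 to 0 °C
Reagents that add atoms: ozone, [O-][O+]=O
Why: Ozonolysis with reductive work-up cuts the temporary ring and leaves ring C with its all-cis substituents, no stereocentre being touched.

Step 8
Reactants: 10 tetraol
Product: 12 (1S,2S,3R)-2-(hydroxymethyl)-1-methyl-3-[(2R)-2-methyloxiran-2-yl]cyclopentan-1-ol, via primary monotosylate 11 (not isolated)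
Conditions: TsCl (1.05 equiv), Bu2SnO (5 mol %), Et3N (1.1 equiv), CH2Cl2, 0 °C; then K2CO3, MeOH, 0 °C
Reagents that add atoms: none
Why: Stannylene-acetal-catalysed tosylation picks the primary OH of the 1,2-diol over the isolated primary OH, and Williamson-type closure keeps the C–O bond at the quaternary carbon, so its configuration is retained.

Step 9
Reactants: 12 epoxy diol
Product: 13 (1R,2S,5R)-2-hydroxy-2-methyl-5-[(2R)-2-methyloxiran-2-yl]cyclopentane-1-carbaldehyde
Conditions: n-Pr4N[RuO4] (5 mol %), NMO (1.5 equiv), 4 Å MS, CH2Cl2, 0 °C; used at once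
Reagents that add atoms: none
Why: Neutral Ley–Griffith oxidation of the only oxidisable alcohol, chosen to spare the acid-sensitive oxirane and the epimerisable α-carbon.

Step 10
Reactants: 14 2-methylphloroglucinol; 15 (R)-2-methylbutanoic acid
Product: 17 (2R)-2-methyl-1-(2,4,6-trihydroxy-3-methylphenyl)butan-1-one, via acid chloride 16 (not isolated)
Conditions: 15, (COCl)2, DMF (cat.), CH2Cl2, 0 °C; then 14, AlCl3 (3.5 equiv), CH2Cl2/PhNO2, 0 to 25 °C; 1 M HCl
Reagents that add atoms: none
Why: Friedel–Crafts acylation at one of the two equivalent free positions; the low temperature is meant to keep the α-stereocentre intact.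

Step 11
Reactants: 13 epoxy aldehyde; 17 acyl-methylphloroglucinol
Product: 19 (2R)-1-[2,4,6-trihydroxy-3-{[(1R,2S,5R)-2-hydroxy-2-methyl-5-[(2R)-2-methyloxiran-2-yl]cyclopentyl]methyl}-5-methylphenyl]-2-methylbutan-1-one, via ortho-quinone methide 18 (not isolated)
Conditions: L-proline (20 mol %), diethyl 2,6-dimethyl-1,4-dihydropyridine-3,5-dicarboxylate (1.3 equiv), CH2Cl2, 25 °C
Reagents that add atoms: none
Why: Organocatalytic three-component reductive alkylation, that is Knoevenagel-type condensation at the only free arene carbon and then Hantzsch ester transfer hydrogenation of the quinone methide, which should be faster than its tautomerisation.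

Step 12
Reactants: 19 coupled epoxide
Product: 20 4-O-triisopropylsilyl ether of 19 (silyl group on the OH para to the acyl group)
Conditions: TIPSCl (1.1 equiv), imidazole, DMF, 0 to 25 °C
Reagents that add atoms: triisopropylsilyl chloride, CC(C)[Si](Cl)(C(C)C)C(C)C
Why: Selective phenol silylation; O-4 is the most acidic OH and the only one not hydrogen-bonded to the acyl group, and tertiary alcohols do not react under these conditions.

Step 13
Reactants: 20 TIPS-steered aryl epoxide
Product: 22 spiro compound lacking only the prenyl group (C-5 R; ring A as the 2-acyl-3,5-dihydroxy-4-methylcyclohexa-2,4-dienone tautomer; cis-hydrindane diol as in the target), via spiro TIPS dienol ether 21 (not isolated)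
Conditions: Cs2CO3 (3 equiv), 4 Å MS, DMSO, 25 to 70 °C; then TBAF (1.2 equiv), THF, 0 °C; 1 M HCl
Reagents that add atoms: none
Why: Proposed new method: the caesium phenoxide of 20 is an ambident enolate whose C-5, the only ring carbon the tether can reach, attacks the oxirane CH2 from the back, so the arene is dearomatised while the C–O bond at the quaternary oxirane carbon stays intact and becomes the tertiary carbinol with retention. The closest known reaction types are Ar1-type phenoxide spiroalkylation, alkylative dearomatisation of acylphloroglucinols with allylic halides and the Stork enolate–epoxide cyclisation, but an oxirane has not been shown as the electrophile at a phloroglucinol carbon. Ring B closes in the 6-endo-tet mode (both oxirane carbons end up in the ring), since the 5-exo alternative needs substitution at a fully substituted carbon and O-alkylation needs an eight-membered ring. Anti opening puts the oxirane oxygen equatorial and its methyl axial in a chair whose other substituents are fixed by the cis-cyclopentane, so the two ortho carbons of the arene compete for one axial site beside that methyl and one free equatorial site. The carbon bearing OTIPS cannot take the axial site, so C-4 should go equatorial (cis to the new OH) and the acyl-chelated C-6 axial, which is the R spiro centre. The carbonate/hydrogen carbonate buffer keeps the cyclopentanol OH and the nascent alkoxide protonated, which should suppress ether formation, and fluoride then removes the steering group.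

Step 14
Reactants: 22 spiro compound
Product: 23 CNP0236509.3 (target; C-3 S, C-5 R)
Conditions: prenyl acetate (1.3 equiv), Pd2(dba)3·CHCl3 (2.5 mol %), (R,R)-DACH-phenyl Trost ligand (7.5 mol %), Et3N (1.1 equiv), CH2Cl2, 0 °C
Reagents that add atoms: prenyl acetate, CC(=O)OCC=C(C)C
Why: Proposed new method: zerovalent palladium ionises prenyl acetate to a 1,1-dimethyl-π-allyl complex that the soft enolate of 22 attacks at the unsubstituted terminus; O-prenylation is reversible and C-1 gives no stable product, so C-3 is the only sink, and because ring B is too far away to bias the faces of C-3, the ligand pocket, which must house the bulky spiro flank and the flat acyl flank differently, is the control element for the S quaternary centre (the sense of induction is to be confirmed on a model, and the enantiomeric ligand is equally available); closest known reaction types: Tsuji–Trost asymmetric prenylation of oxindoles, asymmetric allylic alkylation of cyclic β-keto esters and the racemic palladium-catalysed allylation of acylphloroglucinols.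

Compound list
1 | (1Z,5Z)-cycloocta-1,5-diene | C1C/C=C\CC/C=C\1 | starting material
2 | rac-endo,endo-cis-bicyclo[3.3.0]octane-2,6-diyl diacetate | CC(=O)O[C@H]1CC[C@H]2[C@@H](OC(C)=O)CC[C@@H]12.CC(=O)O[C@@H]1CC[C@@H]2[C@H](OC(C)=O)CC[C@H]12 | intermediate
3 | rac-endo,endo-cis-bicyclo[3.3.0]octane-2,6-diol | O[C@H]1CC[C@H]2[C@@H](O)CC[C@@H]12.O[C@@H]1CC[C@@H]2[C@H](O)CC[C@H]12 | intermediate
4 | (1R,2S,5R,6S)-cis-bicyclo[3.3.0]octane-2,6-diol | O[C@H]1CC[C@H]2[C@@H](O)CC[C@@H]12 | intermediate
5 | (1R,5R)-cis-bicyclo[3.3.0]octane-2,6-dione | O=C1CC[C@H]2C(=O)CC[C@@H]12 | intermediate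
6 | mono(trimethylsilyl) enol ether of 5 | O=C1CC[C@H]2C(O[Si](C)(C)C)=CC[C@@H]12 | intermediate
7 | (1R,5R)-cis-bicyclo[3.3.0]oct-3-ene-2,6-dione | O=C1CC[C@H]2C(=O)C=C[C@@H]12 | intermediate
8 | (1R,2S,5R,6S)-2,6-dimethyl-cis-bicyclo[3.3.0]oct-3-ene-2,6-diol | C[C@]1(O)CC[C@H]2[C@@](C)(O)C=C[C@@H]12 | intermediate
9 | secondary ozonide of 8 (the two acetal carbons are fixed by the bridge and left unassigned) | O1OC2[C@@H]3[C@@H](CC[C@]3(C)O)[C@@](C)(O)C1O2 | intermediate
10 | (1S,2S,3R)-3-[(2R)-1,2-dihydroxypropan-2-yl]-2-(hydroxymethyl)-1-methylcyclopentan-1-ol | OC[C@@H]1[C@@H](CC[C@]1(C)O)[C@@](C)(O)CO | intermediate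
11 | primary monotosylate of the 1,2-diol of 10 | OC[C@@H]1[C@@H](CC[C@]1(C)O)[C@@](C)(O)COS(=O)(=O)c1ccc(C)cc1 | intermediate
12 | (1S,2S,3R)-2-(hydroxymethyl)-1-methyl-3-[(2R)-2-methyloxiran-2-yl]cyclopentan-1-ol | OC[C@@H]1[C@@H](CC[C@]1(C)O)[C@]1(C)CO1 | intermediate
13 | (1R,2S,5R)-2-hydroxy-2-methyl-5-[(2R)-2-methyloxiran-2-yl]cyclopentane-1-carbaldehyde | O=C[C@@H]1[C@@H](CC[C@]1(C)O)[C@]1(C)CO1 | intermediate
14 | 2-methylphloroglucinol (2-methylbenzene-1,3,5-triol) | Cc1c(O)cc(O)cc1O | starting material
15 | (R)-2-methylbutanoic acid | CC[C@@H](C)C(=O)O | starting material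
16 | (R)-2-methylbutanoyl chloride | CC[C@@H](C)C(=O)Cl | intermediate
17 | (2R)-2-methyl-1-(2,4,6-trihydroxy-3-methylphenyl)butan-1-one | CC[C@@H](C)C(=O)c1c(O)cc(O)c(C)c1O | intermediate
18 | ortho-quinone methide from 13 and 17 (alkene geometry open) | CC[C@@H](C)C(=O)C1=C(O)C(C)=C(O)C(=C[C@@H]2[C@@H](CC[C@]2(C)O)[C@]2(C)CO2)C1=O | intermediate
19 | C-5-alkylated acyl-methylphloroglucinol epoxide | CC[C@@H](C)C(=O)c1c(O)c(C)c(O)c(C[C@@H]2[C@@H](CC[C@]2(C)O)[C@]2(C)CO2)c1O | intermediate
20 | 4-O-TIPS ether of 19 | CC[C@@H](C)C(=O)c1c(O)c(C)c(O[Si](C(C)C)(C(C)C)C(C)C)c(C[C@@H]2[C@@H](CC[C@]2(C)O)[C@]2(C)CO2)c1O | intermediate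
21 | spiro TIPS dienol ether (C-5 R) | CC[C@@H](C)C(=O)C1=C(O)C(C)=C(O[Si](C(C)C)(C(C)C)C(C)C)[C@]2(C[C@@H]3[C@@H](CC[C@]3(C)O)[C@@](C)(O)C2)C1=O | intermediate
22 | spiro compound lacking the prenyl group (C-5 R) | CC[C@@H](C)C(=O)C1=C(O)C(C)=C(O)[C@]2(C[C@@H]3[C@@H](CC[C@]3(C)O)[C@@](C)(O)C2)C1=O | intermediate
23 | CNP0236509.3 | CC[C@@H](C)C(=O)C1=C(O)[C@](C)(CC=C(C)C)C(=O)[C@]2(C[C@@H]3[C@@H](CC[C@]3(C)O)[C@@](C)(O)C2)C1=O | target

Total step count: 14. Longest linear sequence: 13 (steps 1 to 9 and 11 to 14).

Steps most likely to fail

Step 13 (labelled). The C–C bond formation may be too slow, because the arene must pass beside the axial methyl group. Loss of the silyl group, or attack of the cyclopentanol oxygen on the oxirane, could then take over. The fallback changes the order of events and uses known chemistry.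
- It sets out from 19, which is first C-prenylated at C-3, the carbon with the smaller substituent. Prenyl bromide in aq KOH at 0 °C is the alkylative dearomatisation known for acylphloroglucinols, and it gives the dearomatised C-3-prenylated epoxide F1.
- The C-3 epimers are separated.
- Ring B is then closed from the more nucleophilic β-triketone dianion (NaH, 2.2 equiv, THF/DMSO) by an enolate–epoxide cyclisation of the Stork type, with the oxirane approaching the ring A face opposite to the prenyl group.
- This comes back to the route at 23.

Step 14 (labelled). Facial selection at C-3 may be poor, or attack may occur at the substituted allyl terminus.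
- The fallback sets out from 22 and uses the best-studied electrophile: Tsuji–Trost asymmetric allylic alkylation with allyl acetate, with the same palladium source and ligand family. This gives the C-3-allyl analogue F2, at which stage a minor epimer can be removed.
- Cross-metathesis with 2-methylbut-2-ene (second-generation Grubbs catalyst, CH2Cl2, 40 °C) turns allyl into prenyl and comes back at 23.

Step 11. The aldehyde α-carbon may epimerise or lose the β-hydroxyl group through the enamine, and the quinone methide may tautomerise to a styrene before it is reduced. The fallback avoids amines and any sp2 carbon next to that centre.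
- It sets out from 11, isolated this time. Oxidation with n-Pr4N[RuO4]/NMO gives an aldehyde that closes onto the neighbouring tertiary OH as the tosyloxy lactol F3.
- Sc(OTf)3 (10 mol %, aq EtOH) promotes C-arylation of the derived oxocarbenium ion by 17, as in the C-glycosylation of phloroacetophenones, to give the 2-aryltetrahydrofuran F4.
- Hydrogenolysis of the benzylic C–O bond (H2, Pd/C, EtOH) gives the hydroxy tosylate F5.
- DBU in CH2Cl2 closes the oxirane, which comes back at 19.

Further compounds
F1 | step 13 | dearomatised C-3-prenylated epoxide (C-3 S) | CC[C@@H](C)C(=O)C1=C(O)[C@](C)(CC=C(C)C)C(=O)C(C[C@@H]2[C@@H](CC[C@]2(C)O)[C@]2(C)CO2)=C1O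
F2 | step 14 | C-3-allyl analogue of the target (C-3 S, C-5 R) | CC[C@@H](C)C(=O)C1=C(O)[C@](C)(CC=C)C(=O)[C@]2(C[C@@H]3[C@@H](CC[C@]3(C)O)[C@@](C)(O)C2)C1=O
F3 | step 11 | cis-fused tosyloxy lactol (anomers) | OC1[C@@H]2[C@@H](CC[C@]2(C)O)[C@@](C)(O1)COS(=O)(=O)c1ccc(C)cc1
F4 | step 11 | cis-fused 2-aryltetrahydrofuran (benzylic epimers) | CC[C@@H](C)C(=O)c1c(O)c(C)c(O)c(C2[C@@H]3[C@@H](CC[C@]3(C)O)[C@@](C)(O2)COS(=O)(=O)c3ccc(C)cc3)c1O
F5 | step 11 | C-5-alkylated hydroxy tosylate | CC[C@@H](C)C(=O)c1c(O)c(C)c(O)c(C[C@@H]2[C@@H](CC[C@]2(C)O)[C@@](C)(O)COS(=O)(=O)c2ccc(C)cc2)c1O
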